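**Retrosynthetic overview**
- Ring A is numbered as in the target phenol: C1 OH, C2 O-aryl, C3 H, C4–C6 Br. Ring B is the 2,4-dibromophenyl ring. Both benzene rings are bought intact, so no ring is formed.
- Feature the plan rests on: the C1 hydroxyl of ring A lies between the C2 aryloxy group and the C6 bromine. An acetyl carbon can hold C1 first, activate C2 for ether formation, and then be exchanged for oxygen.
- C1–O bond (last skeletal event): target phenol ⇐ aryl acetate ⇐ aryl methyl ketone, by Baeyer–Villiger aryl migration.
- C2–O ether bond: ketone ⇐ SNAr of 2,4-dibromophenoxide on the 6-fluoro ketone, with the C1 acetyl as ortho activator.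
- C1–C(acetyl) bond: fluoro ketone ⇐ lithiation of symmetric 1,2,3-tribromo-5-fluorobenzene between F and Br, then acetylation with N-methoxy-N-methylacetamide.

Key step: step 3

Remark on the chemistry: the target is achiral, so no stereochemical element has to be set; the tetrahedral intermediates that carry a stereocentre are racemic and transient.

Step 1
Reactants: 1 1,2,3-tribromo-5-fluorobenzene; 2 N-methoxy-N-methylacetamide
Product: 5 1-(2,3,4-tribromo-6-fluorophenyl)ethan-1-one, via aryllithium 3 (not isolated), via tetrahedral lithium adduct 4 (not isolated)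
Conditions: 1 added to LiN(iPr)2 (1.1 equiv), THF, −78 °C; then 2 (1.5 equiv), −78 °C; 1 M HCl, −78 °C → rt
Reagents that add atoms: none
Why: Directed ortho-lithiation followed by a Weinreb ketone synthesis: the only two ring hydrogens of 1 are symmetry-equivalent and each is acidified by a flanking F and Br, so the amide base (which does not exchange C–Br bonds) can give only aryllithium 3, which is held at −78 °C to prevent aryne formation and should add once to 2 to give chelate 4, which resists over-addition until the acid quench releases the ketone.

Step 2
Reactants: 5 1-(2,3,4-tribromo-6-fluorophenyl)ethan-1-one; 6 2,4-dibromophenol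
Product: 9 1-[2,3,4-tribromo-6-(2,4-dibromophenoxy)phenyl]ethan-1-one, via potassium 2,4-dibromophenoxide 7 (not isolated), via Meisenheimer adduct 8 (not isolated)
Conditions: K2CO3 (1.5 equiv), DMSO, 80 °C
Reagents that add atoms: none
Why: Nucleophilic aromatic substitution (SNAr): the C–F carbon of 5 is ortho to the acetyl group and further activated by the three bromines (meta, para and meta to it), and because addition is rate-limiting fluoride is displaced far faster than any bromide, so phenoxide 7 should enter only at the fluorinated carbon through adduct 8.

Step 3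
Reactants: 9 1-[2,3,4-tribromo-6-(2,4-dibromophenoxy)phenyl]ethan-1-one
Product: 11 2,3,4-tribromo-6-(2,4-dibromophenoxy)phenyl acetate, via Criegee adduct 10 (not isolated)
Conditions: (CF3CO)2O, urea–H2O2, CH2Cl2, 0 °C → rt
Reagents that add atoms: trifluoroperacetic acid, OOC(=O)C(F)(F)F, made in the flask from hydrogen peroxide (as its urea adduct), OO, and trifluoroacetic anhydride, O=C(OC(=O)C(F)(F)F)C(F)(F)F; it delivers one oxygen atom
Why: Baeyer–Villiger oxidation: trifluoroperacetic acid adds to the acid-activated carbonyl of 9 to give Criegee adduct 10, and ring A then shifts from carbon to the adjacent peroxide oxygen as trifluoroacetate leaves, which forms the C1–O bond with the substitution pattern of ring A untouched. The closest known reaction type is the peracid oxidation of 2,6-disubstituted and ortho-alkoxy acetophenones to aryl acetates. No ring is closed and no stereocentre is created. The step needs aryl rather than methyl migration: methyl is the poorest migrating group, the lone pair of the C2 aryloxy oxygen stabilises the positive charge that builds on the migrating ipso carbon, and the acetyl group, pushed out of the ring plane by the C2 aryloxy and C6 bromine substituents, gains relief of strain as ring A moves to oxygen. Chemoselectivity is also needed: the five C–Br bonds are inert to peracid, both rings are too electron-poor for electrophilic hydroxylation, and the strongest common peracid is chosen to overcome slow addition to the shielded carbonyl.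

Step 4
Reactants: 11 2,3,4-tribromo-6-(2,4-dibromophenoxy)phenyl acetate
Product: 13 2,3,4-tribromo-6-(2,4-dibromophenoxy)phenol, via potassium phenoxide 12 (not isolated)
Conditions: K2CO3 (1.5 equiv), MeOH, rt; then 1 M HCl
Reagents that add atoms: none
Why: Base-mediated transesterification (methanolysis) of an aryl acetate: methoxide attacks the accessible acetyl carbonyl and expels the well-stabilised polybrominated phenoxide 12, which the acid work-up protonates, while the diaryl ether and the five C–Br bonds are inert at room temperature.

**Compound list**
1 | 1,2,3-tribromo-5-fluorobenzene | Fc1cc(Br)c(Br)c(Br)c1 | starting material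
2 | N-methoxy-N-methylacetamide | CON(C)C(C)=O | starting material
3 | (2,3,4-tribromo-6-fluorophenyl)lithium | [Li]c1c(F)cc(Br)c(Br)c1Br | intermediate (not isolated)
4 | lithium 1-[methoxy(methyl)amino]-1-(2,3,4-tribromo-6-fluorophenyl)ethan-1-olate (racemic tetrahedral adduct) | CC([O-])(N(C)OC)c1c(F)cc(Br)c(Br)c1Br.[Li+] | intermediate (not isolated)
5 | 1-(2,3,4-tribromo-6-fluorophenyl)ethan-1-one | CC(=O)c1c(F)cc(Br)c(Br)c1Br | intermediate
6 | 2,4-dibromophenol | Oc1ccc(Br)cc1Br | starting material
7 | potassium 2,4-dibromophenoxide | [O-]c1ccc(Br)cc1Br.[K+] | intermediate (not isolated)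
8 | potassium 1-[2,3,4-tribromo-6-(2,4-dibromophenoxy)-6-fluorocyclohexa-2,4-dien-1-ylidene]ethan-1-olate (racemic Meisenheimer adduct) | CC([O-])=C1C(Br)=C(Br)C(Br)=CC1(F)Oc1ccc(Br)cc1Br.[K+] | intermediate (not isolated)
9 | 1-[2,3,4-tribromo-6-(2,4-dibromophenoxy)phenyl]ethan-1-one | CC(=O)c1c(Oc2ccc(Br)cc2Br)cc(Br)c(Br)c1Br | intermediate (key-step precursor)
10 | 1-hydroxy-1-[2,3,4-tribromo-6-(2,4-dibromophenoxy)phenyl]ethyl trifluoroperoxyacetate (racemic Criegee adduct) | CC(O)(OOC(=O)C(F)(F)F)c1c(Oc2ccc(Br)cc2Br)cc(Br)c(Br)c1Br | intermediate (not isolated)
11 | 2,3,4-tribromo-6-(2,4-dibromophenoxy)phenyl acetate | CC(=O)Oc1c(Oc2ccc(Br)cc2Br)cc(Br)c(Br)c1Br | intermediate (key-step product)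
12 | potassium 2,3,4-tribromo-6-(2,4-dibromophenoxy)phenoxide | [O-]c1c(Oc2ccc(Br)cc2Br)cc(Br)c(Br)c1Br.[K+] | intermediate (not isolated)
13 | 2,3,4-tribromo-6-(2,4-dibromophenoxy)phenol | Oc1c(Oc2ccc(Br)cc2Br)cc(Br)c(Br)c1Br | target

**Step count and risks**
Total step count: 4. Longest linear sequence: 4 steps (1 → 5 → 9 → 11 → 13).

Steps most likely to fail:

1. Step 3 (key step). Addition of the peracid to a carbonyl that is shielded on both sides and twisted out of conjugation may be slow enough for the peracid to be consumed unproductively. Methyl migration may also intrude because ring A is electron-poor. The fallback holds C1 as a formyl group, which is far less shielded; peracid oxidation of ortho-aryloxy benzaldehydes to aryl formates is established chemistry. It sets out from 1. Aryllithium 3, generated as in step 1, would be quenched at −78 °C with N,N-dimethylformamide to give lithium (dimethylamino)(2,3,4-tribromo-6-fluorophenyl)methanolate F1 (not isolated), and acid work-up should then release 2,3,4-tribromo-6-fluorobenzaldehyde F2. SNAr with 6 (K2CO3, DMSO, 50 °C) should give 2,3,4-tribromo-6-(2,4-dibromophenoxy)benzaldehyde F3. Dakin-type Baeyer–Villiger oxidation with mCPBA in CH2Cl2 should give 2,3,4-tribromo-6-(2,4-dibromophenoxy)phenyl formate F4. Methanolysis (K2CO3, MeOH, then HCl) brings the sequence back to the route at 13.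

2. Step 1. The aryllithium is hindered and stabilised by two flanking halogens, so acylation at −78 °C may be slow. In that time it can be protonated by the acidic methyl group of the amide, exchange bromine with unreacted 1 (halogen dance), or lose lithium halide to an aryne if the temperature is raised. The fallback separates C–C bond formation from the oxidation level. It sets out from 1: aryllithium 3 would be trapped within minutes at −78 °C with the far more electrophilic acetaldehyde to give, after acid quench, racemic 1-(2,3,4-tribromo-6-fluorophenyl)ethan-1-ol F5. Oxidation with Dess–Martin periodinane (CH2Cl2, rt) returns to the route at 5.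

3. Step 2. 2,4-Dibromophenoxide is a weak, ortho-hindered nucleophile and the acetyl activator is twisted, so substitution at C–F may be slow. Displacement of the bromines ortho and para to the acetyl group, or base-mediated self-condensation of the methyl ketone, could then compete. The fallback reverses the roles of the rings, with ring A as the nucleophile and ring B as the electrophile. It sets out from 5. Treatment with 2-(methanesulfonyl)ethanol and NaH (DMF, 0 °C → rt) should substitute fluoride with a small, strong alkoxide to give 1-{2,3,4-tribromo-6-[2-(methanesulfonyl)ethoxy]phenyl}ethan-1-one F6 (not isolated). This should lose methyl vinyl sulfone by β-elimination under the same conditions and give, after acidification, 1-(2,3,4-tribromo-6-hydroxyphenyl)ethan-1-one F7. O-Arylation of F7 (K2CO3, MeCN, 60 °C) would use (2,4-dibromophenyl)(2,4,6-trimethoxyphenyl)iodonium 4-methylbenzenesulfonate F8. This salt would be prepared in one pot from 2,4-dibromo-1-iodobenzene, mCPBA, TsOH·H2O and 1,3,5-trimethoxybenzene in MeCN. The electron-poor, ortho-substituted dibromophenyl group should be the one transferred, and the sequence comes back to the route at 9.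

**Further compounds**
F1 | step 3 | lithium (dimethylamino)(2,3,4-tribromo-6-fluorophenyl)methanolate (racemic, not isolated) | CN(C)C([O-])c1c(F)cc(Br)c(Br)c1Br.[Li+]
F2 | step 3 | 2,3,4-tribromo-6-fluorobenzaldehyde | O=Cc1c(F)cc(Br)c(Br)c1Br
F3 | step 3 | 2,3,4-tribromo-6-(2,4-dibromophenoxy)benzaldehyde | O=Cc1c(Oc2ccc(Br)cc2Br)cc(Br)c(Br)c1Br
F4 | step 3 | 2,3,4-tribromo-6-(2,4-dibromophenoxy)phenyl formate | O=COc1c(Oc2ccc(Br)cc2Br)cc(Br)c(Br)c1Br
F5 | step 1 | 1-(2,3,4-tribromo-6-fluorophenyl)ethan-1-ol (racemic) | CC(O)c1c(F)cc(Br)c(Br)c1Br
F6 | step 2 | 1-{2,3,4-tribromo-6-[2-(methanesulfonyl)ethoxy]phenyl}ethan-1-one (not isolated) | CC(=O)c1c(OCCS(C)(=O)=O)cc(Br)c(Br)c1Br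
F7 | step 2 | 1-(2,3,4-tribromo-6-hydroxyphenyl)ethan-1-one | CC(=O)c1c(O)cc(Br)c(Br)c1Br
F8 | step 2 | (2,4-dibromophenyl)(2,4,6-trimethoxyphenyl)iodonium 4-methylbenzenesulfonate | COc1cc(OC)c([I+]c2ccc(Br)cc2Br)c(OC)c1.Cc1ccc(cc1)S([O-])(=O)=O
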